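**Strategy.** Everything rests on cutting C12–C13, the bond between the CH2CH2 tether on C9 of the decalin (rings A and B, C8=C9) and the hydroxymethyl-bearing carbon of the Z-trisubstituted C13=C14 alkene. A nickel-electrocatalytic decarboxylative alkenylation unites a primary C12 radical, released from the N-hydroxyphthalimide ester of a sclareol-derived acid, with an (E)-alkenyl iodide that already holds the allylic oxygen, the C16/C17 stereodiad (one Evans syn-aldol) and the γ-lactone. The step exploits that C12 is an unfunctionalised methylene remote from every stereocentre and that the homoallyl radical next to C8=C9 can only rearrange degenerately, so alkene geometry passes unchanged and one desilylation finishes the synthesis.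

Key step: step 12

Remark: atoms are numbered labdane-style (decalin C1–C10 = rings A and B, tether C11–C12, alkene C13=C14, C15, carbinol C16, lactone methine C17); (−)-sclareol, the silyl propargyl ether, oxirane, mono-tert-butyl succinate and (S)-4-benzyloxazolidin-2-one are taken as commercial.

**Step 1**
Reactants: 1 (−)-sclareol
Product: 2 4-[(1R,2R,4aS,8aS)-2-hydroxy-2,5,5,8a-tetramethyldecahydronaphthalen-1-yl]butan-2-one
Conditions: KMnO4, acetone/H2O, 0 °C → rt
Reagents that add atoms: none
Why: Permanganate degradation of the tertiary vinyl carbinol (dihydroxylation, then glycol cleavage) should excise the two vinyl carbons and leave the side-chain methyl ketone, the saturated decalin and the tertiary C8 alcohol being inert and no stereocentre being touched.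

**Step 2**
Reactants: 2 hydroxy ketone
Product: 4 methyl 3-[(4aS,8aS)-2,5,5,8a-tetramethyl-3,4,4a,5,6,7,8,8a-octahydronaphthalen-1-yl]propanoate, via hydroxy acid 3 (not isolated)
Conditions: NaOCl (aq.), 1,4-dioxane, 0 °C → rt, then HCl (aq.); crude 3, H2SO4 (cat.), MeOH, reflux
Reagents that add atoms: methanol, CO; water (as hydroxide), O
Why: A haloform reaction on the alkene-free ketone, then Fischer esterification under E1 dehydration of the tertiary C8 alcohol, should funnel by reversible protonation to the thermodynamically preferred tetrasubstituted C8=C9 alkene, the methyl ester preventing relactonisation; C5 and C10 are untouched.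

**Step 3**
Reactants: 4 methyl ester
Product: 5 3-[(4aS,8aS)-2,5,5,8a-tetramethyl-3,4,4a,5,6,7,8,8a-octahydronaphthalen-1-yl]propanoic acid
Conditions: LiOH, THF/MeOH/H2O, rt; then HCl (1 M), 0 °C
Reagents that add atoms: lithium hydroxide, [Li+].[OH-]
Why: Ester saponification by acyl–oxygen cleavage should proceed without touching the alkene, and cold dilute acidification avoids acid-induced lactonisation onto C8=C9.

**Step 4**
Reactants: 5 acid
Product: 6 1,3-dioxoisoindolin-2-yl 3-[(4aS,8aS)-2,5,5,8a-tetramethyl-3,4,4a,5,6,7,8,8a-octahydronaphthalen-1-yl]propanoate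
Conditions: N-hydroxyphthalimide, DIC, DMAP (cat.), CH2Cl2, rt
Reagents that add atoms: N-hydroxyphthalimide, ON1C(=O)c2ccccc2C1=O
Why: Carbodiimide (Steglich-type) esterification should give the redox-active ester under neutral conditions that leave the acid-sensitive γ,δ-unsaturated acid intact.

**Step 5**
Reactants: 7 tert-butyldimethyl(prop-2-yn-1-yloxy)silane; 8 oxirane
Product: 10 5-[(tert-butyldimethylsilyl)oxy]pent-3-yn-1-ol, via lithium acetylide 9 (not isolated)
Conditions: n-BuLi, THF, −78 °C; then oxirane, DMPU, −78 °C → rt; H2O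
Reagents that add atoms: none
Why: SN2 opening of oxirane by the lithium acetylide should add the two-carbon alcohol arm (future C15 and C16) without affecting the silyl ether.

**Step 6**
Reactants: 10 alkynol
Product: 11 5-[(tert-butyldimethylsilyl)oxy]pent-3-ynal
Conditions: Dess–Martin periodinane, CH2Cl2, 0 °C → rt; used crude at once
Reagents that add atoms: none
Why: Dess–Martin oxidation is mild and non-basic, which should deliver the β,γ-alkynyl aldehyde without isomerisation to the allenal.

**Step 7**
Reactants: 12 4-tert-butoxy-4-oxobutanoic acid (mono-tert-butyl succinate); 13 (S)-4-benzyloxazolidin-2-one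
Product: 14 tert-butyl 4-[(4S)-4-benzyl-2-oxo-1,3-oxazolidin-3-yl]-4-oxobutanoate
Conditions: DCC, DMAP (cat.), CH2Cl2, 0 °C → rt
Reagents that add atoms: none
Why: Carbodiimide/DMAP N-acylation of the oxazolidinone with the free acid should give the imide directly, the tert-butyl ester being inert.

**Step 8**
Reactants: 14 imide; 11 aldehyde
Product: 16 tert-butyl (3S,4R)-3-{[(4S)-4-benzyl-2-oxo-1,3-oxazolidin-3-yl]carbonyl}-8-[(tert-butyldimethylsilyl)oxy]-4-hydroxyoct-6-ynoate, via boron enolate 15 (not isolated)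
Conditions: Bu2BOTf, iPr2NEt, CH2Cl2, −78 → 0 °C; then 11, −78 → 0 °C; pH 7 buffer, MeOH, H2O2
Reagents that add atoms: none
Why: Evans syn-aldol: the Z-boron enolate, formed regioselectively at the imide α-CH2, should add through a closed Zimmerman–Traxler transition state on the face away from the benzyl group, setting C17 and C16 together in the required syn relationship, while the tert-butyl ester resists lactonisation onto the new hydroxyl.

**Step 9**
Reactants: 16 aldol adduct
Product: 17 tert-butyl (3S,4R)-3-{[(4S)-4-benzyl-2-oxo-1,3-oxazolidin-3-yl]carbonyl}-4,8-bis[(tert-butyldimethylsilyl)oxy]oct-6-ynoate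
Conditions: TBSOTf, 2,6-lutidine, CH2Cl2, −78 °C
Reagents that add atoms: tert-butyldimethylsilyl triflate, CC(C)(C)[Si](C)(C)OS(=O)(=O)C(F)(F)F
Why: Low-temperature silylation should block the C16 hydroxyl (so that only the C17 hydroxymethyl can later lactonise) without retro-aldol cleavage or attack on the tert-butyl ester.

**Step 10**
Reactants: 17 silylated imide
Product: 19 (4R)-4-[(1R)-1,5-bis[(tert-butyldimethylsilyl)oxy]pent-3-yn-1-yl]oxolan-2-one, via hydroxy tert-butyl ester 18 (not isolated)
Conditions: LiBH4, MeOH, THF, 0 °C; then CSA (cat.), toluene, 60 °C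
Reagents that add atoms: none
Why: Reductive removal of the auxiliary at the exocyclic imide carbonyl (the tert-butyl ester survives) and acid-catalysed transesterification should close the γ-lactone by 5-exo-trig attack of the new primary alcohol, with C16 and C17 unaffected.

**Step 11**
Reactants: 19 alkynyl lactone
Product: 21 (4R)-4-[(1R,3E)-1,5-bis[(tert-butyldimethylsilyl)oxy]-4-iodopent-3-en-1-yl]oxolan-2-one, via alkenylstannane 20 (not isolated)
Conditions: Bu3SnH, Pd(PPh3)2Cl2 (cat.), THF, rt; then I2, CH2Cl2, 0 °C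
Reagents that add atoms: iodine, I-I
Why: Palladium-catalysed syn-hydrostannation should place tin on C13 (the alkyne carbon next to the propargylic oxygen) and hydrogen on C14 from the same face, and iododestannylation with retention then gives the (E)-iodide in which the silyloxymethyl group and C15 are cis, as the target requires.

**Step 12**
Reactants: 6 redox-active ester (excess); 21 alkenyl iodide
Product: 22 (4R)-4-[(1R,3Z)-1-[(tert-butyldimethylsilyl)oxy]-4-{[(tert-butyldimethylsilyl)oxy]methyl}-6-[(4aS,8aS)-2,5,5,8a-tetramethyl-3,4,4a,5,6,7,8,8a-octahydronaphthalen-1-yl]hex-3-en-1-yl]oxolan-2-one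
Conditions: NiCl2·6H2O (10 mol%), 2,2'-bipyridine (10 mol%), AgNO3 (0.3 equiv), DMF, Mg anode / reticulated vitreous carbon cathode, undivided cell, constant current (ca. 2.5 F/mol), rt
Reagents that add atoms: none
Why: Cathodically generated low-valent nickel inserts into the C13–I bond of 21 with retention of geometry, while single-electron reduction of ester 6 (assisted by the silver-nanoparticle layer that AgNO3 deposits on the cathode) releases phthalimide anion, CO2 and the primary C12 radical; capture of this radical by the alkenylnickel species and reductive elimination from trivalent nickel forge the C12–C13 bond, the Mg anode supplying the electrons. The closest known reaction type is the nickel-electrocatalytic decarboxylative alkenylation of redox-active esters with alkenyl halides used for modular polyene terpenoid assembly. No ring is closed and no stereocentre is created: the Z geometry of C13=C14 is inherited from the (E)-iodide, and C5, C10, C16 and C17 are remote from the reacting centres. The step needs cross-coupling to outrun homocoupling and a radical that neither rearranges nor cyclises; the substrate secures the latter because the homoallyl/cyclopropylcarbinyl manifold of the C12 radical is degenerate (C11 and C12 are both CH2 groups on C9) and the tetrasubstituted C8=C9 alkene offers only a disfavoured four-membered closure, while an excess of the cheap ester 6 compensates for dimerisation. Lactone, silyl ethers and the tetrasubstituted alkene should be inert to the mild, near-neutral reductive medium.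

**Step 13**
Reactants: 22 bis-silyl ether
Product: 23 (4R)-4-[(1R,3Z)-1-hydroxy-4-(hydroxymethyl)-6-[(4aS,8aS)-2,5,5,8a-tetramethyl-3,4,4a,5,6,7,8,8a-octahydronaphthalen-1-yl]hex-3-en-1-yl]oxolan-2-one (CNP0164639.2)
Conditions: HF·pyridine, pyridine, THF, 0 °C → rt
Reagents that add atoms: none
Why: Buffered, non-basic fluoride desilylation should free both hydroxyls without translactonisation of the C16 hydroxyl onto the lactone or isomerisation of either alkene.

**Compound list**
1 | (−)-sclareol, (1R,2R,4aS,8aS)-1-[(3R)-3-hydroxy-3-methylpent-4-en-1-yl]-2,5,5,8a-tetramethyldecahydronaphthalen-2-ol | CC1(CCC[C@]2([C@H]1CC[C@@]([C@@H]2CC[C@](C)(C=C)O)(C)O)C)C | starting material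
2 | 4-[(1R,2R,4aS,8aS)-2-hydroxy-2,5,5,8a-tetramethyldecahydronaphthalen-1-yl]butan-2-one | CC1(CCC[C@]2([C@H]1CC[C@@]([C@@H]2CCC(C)=O)(C)O)C)C | intermediate
3 | 3-[(1R,2R,4aS,8aS)-2-hydroxy-2,5,5,8a-tetramethyldecahydronaphthalen-1-yl]propanoic acid | CC1(CCC[C@]2([C@H]1CC[C@@]([C@@H]2CCC(O)=O)(C)O)C)C | intermediate
4 | methyl 3-[(4aS,8aS)-2,5,5,8a-tetramethyl-3,4,4a,5,6,7,8,8a-octahydronaphthalen-1-yl]propanoate | CC1=C(CCC(=O)OC)[C@@]2(C)CCCC(C)(C)[C@@H]2CC1 | intermediate
5 | 3-[(4aS,8aS)-2,5,5,8a-tetramethyl-3,4,4a,5,6,7,8,8a-octahydronaphthalen-1-yl]propanoic acid | CC1=C(CCC(=O)O)[C@@]2(C)CCCC(C)(C)[C@@H]2CC1 | intermediate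
6 | N-hydroxyphthalimide ester of 5 | CC1=C(CCC(=O)ON3C(=O)c4ccccc4C3=O)[C@@]2(C)CCCC(C)(C)[C@@H]2CC1 | intermediate
7 | tert-butyldimethyl(prop-2-yn-1-yloxy)silane | C#CCO[Si](C)(C)C(C)(C)C | starting material
8 | oxirane | C1CO1 | starting material
9 | lithium acetylide of 7 | [Li]C#CCO[Si](C)(C)C(C)(C)C | intermediate
10 | 5-[(tert-butyldimethylsilyl)oxy]pent-3-yn-1-ol | OCCC#CCO[Si](C)(C)C(C)(C)C | intermediate
11 | 5-[(tert-butyldimethylsilyl)oxy]pent-3-ynal | O=CCC#CCO[Si](C)(C)C(C)(C)C | intermediate
12 | 4-tert-butoxy-4-oxobutanoic acid | CC(C)(C)OC(=O)CCC(O)=O | starting material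
13 | (S)-4-benzyloxazolidin-2-one | O=C1N[C@@H](Cc2ccccc2)CO1 | starting material
14 | tert-butyl 4-[(4S)-4-benzyl-2-oxo-1,3-oxazolidin-3-yl]-4-oxobutanoate | O=C1OC[C@H](Cc2ccccc2)N1C(=O)CCC(=O)OC(C)(C)C | intermediate
15 | (Z)-dibutylboron enolate of 14 | O=C1OC[C@H](Cc2ccccc2)N1/C(OB(CCCC)CCCC)=C/CC(=O)OC(C)(C)C | intermediate
16 | tert-butyl (3S,4R)-3-{[(4S)-4-benzyl-2-oxo-1,3-oxazolidin-3-yl]carbonyl}-8-[(tert-butyldimethylsilyl)oxy]-4-hydroxyoct-6-ynoate | O=C1OC[C@H](Cc2ccccc2)N1C(=O)[C@@H](CC(=O)OC(C)(C)C)[C@H](O)CC#CCO[Si](C)(C)C(C)(C)C | intermediate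
17 | tert-butyl (3S,4R)-3-{[(4S)-4-benzyl-2-oxo-1,3-oxazolidin-3-yl]carbonyl}-4,8-bis[(tert-butyldimethylsilyl)oxy]oct-6-ynoate | O=C1OC[C@H](Cc2ccccc2)N1C(=O)[C@@H](CC(=O)OC(C)(C)C)[C@H](O[Si](C)(C)C(C)(C)C)CC#CCO[Si](C)(C)C(C)(C)C | intermediate
18 | tert-butyl (3R,4R)-4,8-bis[(tert-butyldimethylsilyl)oxy]-3-(hydroxymethyl)oct-6-ynoate | OC[C@@H](CC(=O)OC(C)(C)C)[C@H](O[Si](C)(C)C(C)(C)C)CC#CCO[Si](C)(C)C(C)(C)C | intermediate
19 | (4R)-4-[(1R)-1,5-bis[(tert-butyldimethylsilyl)oxy]pent-3-yn-1-yl]oxolan-2-one | CC(C)(C)[Si](C)(C)OCC#CC[C@@H](O[Si](C)(C)C(C)(C)C)[C@H]1COC(=O)C1 | intermediate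
20 | (4R)-4-[(1R,3E)-1,5-bis[(tert-butyldimethylsilyl)oxy]-4-(tributylstannyl)pent-3-en-1-yl]oxolan-2-one | CCCC[Sn](CCCC)(CCCC)/C(=C/C[C@@H](O[Si](C)(C)C(C)(C)C)[C@H]1COC(=O)C1)CO[Si](C)(C)C(C)(C)C | intermediate
21 | (4R)-4-[(1R,3E)-1,5-bis[(tert-butyldimethylsilyl)oxy]-4-iodopent-3-en-1-yl]oxolan-2-one | I/C(=C/C[C@@H](O[Si](C)(C)C(C)(C)C)[C@H]1COC(=O)C1)CO[Si](C)(C)C(C)(C)C | intermediate
22 | bis-silyl ether of the target (16-O-TBS, allylic O-TBS) | CC1=C(CC/C(=C/C[C@@H](O[Si](C)(C)C(C)(C)C)[C@H]2COC(=O)C2)CO[Si](C)(C)C(C)(C)C)[C@@]2(C)CCCC(C)(C)[C@@H]2CC1 | intermediate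
23 | (4R)-4-[(1R,3Z)-1-hydroxy-4-(hydroxymethyl)-6-[(4aS,8aS)-2,5,5,8a-tetramethyl-3,4,4a,5,6,7,8,8a-octahydronaphthalen-1-yl]hex-3-en-1-yl]oxolan-2-one | CC1=C(CC/C(=C/C[C@@H](O)[C@H]2COC(=O)C2)CO)[C@@]2(C)CCCC(C)(C)[C@@H]2CC1 | target

**Step count.** Total: 13 steps. Longest linear sequence: 8 steps (7 → 10 → 11 → 16 → 17 → 19 → 21 → 22 → 23).

**Steps most likely to fail**

1. Step 12. The redox-active ester may be reduced before the hindered, fully substituted alkenyl iodide has undergone oxidative addition. The C12 radical would then dimerise or abstract hydrogen (for example by 1,5-transfer from the C8 methyl) instead of being captured at nickel, and the iodide would be lost by protodehalogenation. Fallback from 6, returning at 22: visible-light iododecarboxylation (LiI, PPh3 cat., blue light, acetone) should give the homoallylic iodide F1, the radical being trapped by iodine far faster than it can rearrange. Zinc insertion (Zn dust, LiCl, THF) then gives the alkylzinc iodide F2, and a two-electron Negishi coupling of F2 with 21 (Pd(dppf)Cl2, THF/DMA, rt) leads back to 22.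

2. Step 11. Hydrostannation may place tin on C14 instead of C13, because the silyl ether biases the unsymmetrical internal alkyne only weakly. Fallback from 19, returning at 21: selective cleavage of the primary silyl ether (PPTS, EtOH, rt) gives the propargylic alcohol F3. Its free hydroxyl should direct palladium-catalysed syn-hydrostannation (Bu3SnH, Pd(PPh3)2Cl2, THF) to C13, giving the hydroxy stannane F4. Iododestannylation (I2, CH2Cl2, 0 °C) gives the iodo allylic alcohol F5, and resilylation (TBSCl, imidazole, DMF) returns to 21.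

3. Step 2. Equilibration to the tetrasubstituted alkene may be incomplete, leaving the trisubstituted C7=C8 isomer, or the tertiary cation may be diverted into the six-membered lactone. Fallback from 3, returning at 4: the isolated hydroxy acid is methylated (TMSCHN2, MeOH/toluene) to the hydroxy ester F6. Kinetic, non-acidic dehydration through the chlorosulfite (SOCl2, pyridine, CH2Cl2, −78 °C) gives mainly the exocyclic alkene ester F7. A separate iodine-catalysed isomerisation (I2 cat., benzene, reflux) then moves the double bond into the C8=C9 position to give 4.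

**Further compounds**
F1 | step 12 | (4aS,8aS)-1-(2-iodoethyl)-2,5,5,8a-tetramethyl-3,4,4a,5,6,7,8,8a-octahydronaphthalene | CC1=C(CCI)[C@@]2(C)CCCC(C)(C)[C@@H]2CC1
F2 | step 12 | {2-[(4aS,8aS)-2,5,5,8a-tetramethyl-3,4,4a,5,6,7,8,8a-octahydronaphthalen-1-yl]ethyl}zinc iodide | CC1=C(CC[Zn]I)[C@@]2(C)CCCC(C)(C)[C@@H]2CC1
F3 | step 11 | (4R)-4-[(1R)-1-[(tert-butyldimethylsilyl)oxy]-5-hydroxypent-3-yn-1-yl]oxolan-2-one | OCC#CC[C@@H](O[Si](C)(C)C(C)(C)C)[C@H]1COC(=O)C1
F4 | step 11 | (4R)-4-[(1R,3E)-1-[(tert-butyldimethylsilyl)oxy]-5-hydroxy-4-(tributylstannyl)pent-3-en-1-yl]oxolan-2-one | CCCC[Sn](CCCC)(CCCC)/C(=C/C[C@@H](O[Si](C)(C)C(C)(C)C)[C@H]1COC(=O)C1)CO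
F5 | step 11 | (4R)-4-[(1R,3E)-1-[(tert-butyldimethylsilyl)oxy]-5-hydroxy-4-iodopent-3-en-1-yl]oxolan-2-one | I/C(=C/C[C@@H](O[Si](C)(C)C(C)(C)C)[C@H]1COC(=O)C1)CO
F6 | step 2 | methyl 3-[(1R,2R,4aS,8aS)-2-hydroxy-2,5,5,8a-tetramethyldecahydronaphthalen-1-yl]propanoate | CC1(CCC[C@]2([C@H]1CC[C@@]([C@@H]2CCC(=O)OC)(C)O)C)C
F7 | step 2 | methyl 3-[(1S,4aS,8aS)-5,5,8a-trimethyl-2-methylidenedecahydronaphthalen-1-yl]propanoate | CC1(CCC[C@]2([C@H]1CCC(=C)[C@@H]2CCC(=O)OC)C)C
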